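**Retrosynthetic overview**
1. The enone is cut by a Claisen–Schmidt disconnection into 4-hydroxyacetophenone and the dihydrobenzofuran-5-carbaldehyde 9. Its CHO and OMe groups come from phenol-directed ortho-formylation and O-methylation of the 4-hydroxy-dihydrobenzofuran 6.
2. The C(CH3)2OH group is a hydrated isopropenyl group (Mukaiyama hydration), so 6 goes back to (S)-2-isopropenyl-2,3-dihydrobenzofuran-4-ol 4.
3. The dihydrofuran ring is the only ring made in the route (both benzene rings are bought) and is formed first. It is cut at C3–C3a and O1–C2 into 2-iodoresorcinol and isoprene, joined by one enantioselective Pd-catalysed Heck/allylic etherification [3+2] heteroannulation that also sets C2.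
4. Enabling feature: C3a lies between the two oxygen-bearing carbons C4 and C7a of the benzene ring (position 2 of a resorcinol, iodinated in the twofold-symmetric 1). C3–C2–C(CH3)2 is an isoprene unit, so C2 is allylic and becomes the terminus of a π-allylpalladium that O1 attacks.

Key step: step 1

Assumption: the sense of induction of the chiral ligand is assigned by analogy only, so the ligand enantiomer that leads to the (S) configuration at C2 is to be selected in a preliminary run.

**Step 1**
Reactants: 1 2-iodoresorcinol (2-iodobenzene-1,3-diol); 2 isoprene (2-methylbuta-1,3-diene)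
Product: 4 (S)-2-(prop-1-en-2-yl)-2,3-dihydro-1-benzofuran-4-ol, via allylpalladium iodide 3 (not isolated)
Conditions: Pd2(dba)3·CHCl3 (5 mol %), chiral tert-butanesulfinamide monophosphine ligand (TY-Phos type, 20 mol %), NaOPh (2.2 equiv), isoprene (3 equiv), CH2Cl2, 40 °C, sealed tube
Reagents that add atoms: none
Why: Oxidative addition of zerovalent palladium into the C–I bond of 1 gives an arylpalladium iodide that inserts the less substituted vinyl group of isoprene with the aryl group going to the terminal CH2 (new aryl C–CH2 bond), leaving allylpalladium species 3, whose phenoxide oxygen then attacks the internal allyl terminus (new O–CH bond) and releases zerovalent palladium. The closest known reaction type is the Larock heteroannulation of ortho-halophenols with 1,3-dienes in its enantioselective Heck/Tsuji–Trost form. The dihydrofuran ring closes in the 5-exo mode at the allyl terminus that bears the benzylic CH2, since attack at the far CH2 terminus would need a seven-membered ring. The C2 stereocentre is set by the chiral ligand on palladium, which discriminates between the two rapidly interconverting (pi-sigma-pi) diastereomeric allyl complexes in the C–O bond-forming step. The step needs insertion into the monosubstituted rather than the 1,1-disubstituted double bond of isoprene, which the lower steric demand of the CH=CH2 terminus secures. No differentiation of the two hydroxyl groups is needed, because the twofold-symmetric 2,6-dihydroxyaryl group gives the same product whichever oxygen closes.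

**Step 2**
Reactants: 4 (S)-2-(prop-1-en-2-yl)-2,3-dihydro-1-benzofuran-4-ol
Product: 6 (S)-2-(2-hydroxypropan-2-yl)-2,3-dihydro-1-benzofuran-4-ol, via tertiary hydroperoxide 5 (not isolated)
Conditions: Co(acac)2 (10 mol %), PhSiH3 (2.5 equiv), O2 (1 atm), THF/i-PrOH, rt
Reagents that add atoms: dioxygen, O=O
Why: Mukaiyama hydration: hydrogen-atom transfer from a cobalt hydride to the 1,1-disubstituted alkene gives the tertiary radical, which O2 should trap faster than it can fragment, and the peroxy species 5 is reduced in situ by the silane to the Markovnikov tertiary alcohol without involving the C2 stereocentre.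

**Step 3**
Reactants: 6 (S)-2-(2-hydroxypropan-2-yl)-2,3-dihydro-1-benzofuran-4-ol
Product: 8 (S)-4-hydroxy-2-(2-hydroxypropan-2-yl)-2,3-dihydro-1-benzofuran-5-carbaldehyde, via hydroxymethyl phenol 7 (not isolated)
Conditions: MgCl2 (anhydrous, 2 equiv), Et3N (4 equiv), (CH2O)n (6 equiv), MeCN, reflux; then 1 M HCl, 0 °C
Reagents that add atoms: paraformaldehyde (as formaldehyde), C=O
Why: Magnesium-mediated ortho-formylation of a phenol (Casnati–Skattebøl reaction): the magnesium phenoxide delivers formaldehyde to C5, the only free ortho position, and the salicyl alcohol 7 is oxidised by a second formaldehyde in an Oppenauer-type hydride transfer, while the chelate-controlled process does not reach the para position C7.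

**Step 4**
Reactants: 8 (S)-4-hydroxy-2-(2-hydroxypropan-2-yl)-2,3-dihydro-1-benzofuran-5-carbaldehyde
Product: 9 (S)-2-(2-hydroxypropan-2-yl)-4-methoxy-2,3-dihydro-1-benzofuran-5-carbaldehyde
Conditions: MeI (1.5 equiv), K2CO3 (2 equiv), DMF, rt to 40 °C
Reagents that add atoms: iodomethane, CI
Why: Williamson etherification: K2CO3 deprotonates only the acidic, aldehyde-conjugated phenol, so methylation should be selective over the tertiary alcohol.

**Step 5**
Reactants: 9 (S)-2-(2-hydroxypropan-2-yl)-4-methoxy-2,3-dihydro-1-benzofuran-5-carbaldehyde; 10 4-hydroxyacetophenone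
Product: 12 (E)-3-[(2S)-2-(2-hydroxypropan-2-yl)-4-methoxy-2,3-dihydro-1-benzofuran-5-yl]-1-(4-hydroxyphenyl)prop-2-en-1-one, via aldol adduct 11 (not isolated)
Conditions: KOH (6 equiv), EtOH/H2O, rt to 50 °C; then cold 1 M HCl to pH 5–6
Reagents that add atoms: none
Why: Claisen–Schmidt condensation: the enolate of 10 adds to the non-enolisable aldehyde 9 and the aldol adduct 11 loses water by an E1cB pathway to the conjugated, thermodynamically favoured E-enone, while the C2 stereocentre carries no acidic hydrogen and is untouched.

**Compound list**
1 | 2-iodoresorcinol (2-iodobenzene-1,3-diol) | Oc1cccc(O)c1I | starting material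
2 | isoprene (2-methylbuta-1,3-diene) | C=CC(C)=C | starting material
3 | allylpalladium iodide from the Heck insertion, drawn in its sigma-allyl form [1-(2,6-dihydroxyphenyl)-3-methylbut-3-en-2-yl]palladium iodide (divalent palladium; phosphine ligand omitted) | CC(=C)C([Pd]I)Cc1c(O)cccc1O | intermediate
4 | (S)-2-(prop-1-en-2-yl)-2,3-dihydro-1-benzofuran-4-ol | Oc1cccc2c1C[C@@H](C(C)=C)O2 | intermediate
5 | (S)-2-(2-hydroperoxypropan-2-yl)-2,3-dihydro-1-benzofuran-4-ol | Oc1cccc2c1C[C@@H](C(C)(C)OO)O2 | intermediate
6 | (S)-2-(2-hydroxypropan-2-yl)-2,3-dihydro-1-benzofuran-4-ol | Oc1cccc2c1C[C@@H](C(C)(C)O)O2 | intermediate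
7 | (S)-5-(hydroxymethyl)-2-(2-hydroxypropan-2-yl)-2,3-dihydro-1-benzofuran-4-ol (present as its magnesium phenoxide) | OCc1ccc2c(c1O)C[C@@H](C(C)(C)O)O2 | intermediate
8 | (S)-4-hydroxy-2-(2-hydroxypropan-2-yl)-2,3-dihydro-1-benzofuran-5-carbaldehyde | O=Cc1ccc2c(c1O)C[C@@H](C(C)(C)O)O2 | intermediate
9 | (S)-2-(2-hydroxypropan-2-yl)-4-methoxy-2,3-dihydro-1-benzofuran-5-carbaldehyde | COc1c(C=O)ccc2c1C[C@@H](C(C)(C)O)O2 | intermediate
10 | 4-hydroxyacetophenone | CC(=O)c1ccc(O)cc1 | starting material
11 | 3-hydroxy-3-[(2S)-2-(2-hydroxypropan-2-yl)-4-methoxy-2,3-dihydro-1-benzofuran-5-yl]-1-(4-hydroxyphenyl)propan-1-one (both carbinol epimers) | COc1c(C(O)CC(=O)c2ccc(O)cc2)ccc2c1C[C@@H](C(C)(C)O)O2 | intermediate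
12 | (E)-3-[(2S)-2-(2-hydroxypropan-2-yl)-4-methoxy-2,3-dihydro-1-benzofuran-5-yl]-1-(4-hydroxyphenyl)prop-2-en-1-one | COc1c(/C=C/C(=O)c2ccc(O)cc2)ccc2c1C[C@@H](C(C)(C)O)O2 | target

**Total step count:** 5. **Longest linear sequence:** 5 steps (from 1 to 12).

**Steps most likely to fail**

Step 1. Oxidative addition into the hindered, electron-rich C–I bond flanked by two oxygens may be slow, so that hydrodeiodination competes. Facial discrimination in the C–O bond-forming step may also be insufficient, which would erode the enantiomeric purity of the only stereocentre. The fallback takes the stereocentre from a reagent-controlled epoxidation instead of a chiral palladium catalyst. It sets out from 1. Bis-silylation (TBSCl, imidazole, DMF) should give 2-iodo-1,3-bis(tert-butyldimethylsilyloxy)benzene F1. Iodine–magnesium exchange (i-PrMgCl·LiCl, THF, −20 °C) followed by copper-catalysed coupling with prenyl bromide at its primary carbon (Li2CuCl4 cat.) should give 1,3-bis(tert-butyldimethylsilyloxy)-2-(3-methylbut-2-en-1-yl)benzene F2. Shi epoxidation (fructose-derived ketone of the enantiomeric series that gives the R epoxide, Oxone (2KHSO5·KHSO4·K2SO4), K2CO3 buffer, MeCN/dimethoxymethane/H2O, 0 °C) should give (R)-3-[2,6-bis(tert-butyldimethylsilyloxy)benzyl]-2,2-dimethyloxirane F3. TBAF in THF should then free the phenols, and one phenoxide should open the epoxide at its secondary carbon in a 5-exo-tet closure with inversion. This fallback comes back to the route at 6, so step 2 is bypassed as well.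

Step 2. Radical-chain oxidation of the free, electron-rich phenol under the aerobic cobalt conditions may compete. Cobalt-hydride-mediated isomerisation or reduction of the alkene may occur when O2 supply is limiting, and reduction of the peroxy intermediate may be incomplete. The fallback is an ionic two-stage Markovnikov hydration that sets out from 4. Epoxidation of the 1,1-disubstituted alkene (mCPBA, NaHCO3, CH2Cl2, 0 °C) should give (2S)-2-(2-methyloxiran-2-yl)-2,3-dihydro-1-benzofuran-4-ol F4 as a mixture of epoxide epimers, which is of no consequence. Hydride opening at the unsubstituted epoxide carbon (LiAlH4, THF, 0 °C) should then give the tertiary alcohol. This fallback comes back to the route at 6.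

Step 5. Deprotonation of the phenol of 10 lowers the acidity of its methyl ketone, so enolate formation and addition to the electron-rich, ortho-substituted aldehyde may be slow. Cannizzaro disproportionation of 9 can then compete. The fallback builds the enone by a base-free Wittig olefination and sets out from 10, using 9 as the partner. α-Bromination (CuBr2, EtOAc/CHCl3, reflux) should give 2-bromo-1-(4-hydroxyphenyl)ethan-1-one F5. PPh3 in MeCN should give [2-(4-hydroxyphenyl)-2-oxoethyl]triphenylphosphonium bromide F6. Aqueous NaOH, then adjustment to pH 8, should give the stabilised ylide 1-(4-hydroxyphenyl)-2-(triphenyl-λ5-phosphanylidene)ethan-1-one F7. Heating F7 with 9 in toluene at reflux should give the E-enone, as expected for a keto-stabilised ylide. This fallback comes back to the route at 12.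

**Further compounds**
F1 | step 1 | 2-iodo-1,3-bis(tert-butyldimethylsilyloxy)benzene | CC(C)(C)[Si](C)(C)Oc1cccc(O[Si](C)(C)C(C)(C)C)c1I
F2 | step 1 | 1,3-bis(tert-butyldimethylsilyloxy)-2-(3-methylbut-2-en-1-yl)benzene | CC(C)=CCc1c(O[Si](C)(C)C(C)(C)C)cccc1O[Si](C)(C)C(C)(C)C
F3 | step 1 | (R)-3-[2,6-bis(tert-butyldimethylsilyloxy)benzyl]-2,2-dimethyloxirane | CC1(C)O[C@@H]1Cc1c(O[Si](C)(C)C(C)(C)C)cccc1O[Si](C)(C)C(C)(C)C
F4 | step 2 | (2S)-2-(2-methyloxiran-2-yl)-2,3-dihydro-1-benzofuran-4-ol (epoxide epimers) | Oc1cccc2c1C[C@@H](C1(C)CO1)O2
F5 | step 5 | 2-bromo-1-(4-hydroxyphenyl)ethan-1-one | O=C(CBr)c1ccc(O)cc1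
F6 | step 5 | [2-(4-hydroxyphenyl)-2-oxoethyl]triphenylphosphonium bromide | O=C(C[P+](c1ccccc1)(c1ccccc1)c1ccccc1)c1ccc(O)cc1.[Br-]
F7 | step 5 | 1-(4-hydroxyphenyl)-2-(triphenyl-λ5-phosphanylidene)ethan-1-one | O=C(C=P(c1ccccc1)(c1ccccc1)c1ccccc1)c1ccc(O)cc1
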